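Atoms of the reduced upper unit carry chromone numbers (O1, C2 … C8a); atoms of the aromatic lower unit carry primed numbers. Ar(PMB) stands for the 7-(4-methoxybenzyloxy)-4-oxo-2-(2-phenylethyl)-4H-chromen-6-yl group. The route uses compounds 1–18, numbered in the order in which they appear in the steps; the full list follows the steps.

## Analysis of the target

The target is an ether-linked dimer of two 2-(2-phenylethyl)chromones. The lower unit is a fully aromatic 7'-hydroxychromone that carries the ether oxygen at C6'. The upper unit is a γ-pyranone fused to a saturated carbocycle (C5–C8) in which every carbon bears oxygen: the aryl ether at C5 and free hydroxyls at C6, C7 and C8. The four contiguous stereocentres are 5S,6S,7R,8S, that is 5,6-trans, 6,7-cis and 7,8-trans, so the C5 aryloxy group and the C8 hydroxyl share one face and the cis-6,7-diol occupies the other. The C5–O and C8–O bonds are allylic to the pyranone C4a=C8a bond and the ring is only two eliminations away from an aromatic chromone, so acid, base and heat all threaten aromatisation; the pyranone opens with hydroxide and the 7'-phenol is acidic. The synthesis is hard because four adjacent oxygenated stereocentres must be raised on a ring that tends to become flat, and a secondary alkyl aryl ether must be made at the peri position C5 without ionising it. The feature used is that C5 and C8 are the para-related carbons of a 5,8-dioxygenated chromone: dearomatisation with C8 held as a dimethyl ketal makes C5 a prochiral ketone and leaves C6=C7 as the only isolated alkene, so one catalytic reduction at C5 can be relayed to C6 and C7 (anti cis-dihydroxylation) and from there to C8 (hydroxyl-directed hydride delivery).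

## Retrosynthetic reasoning

**18 from 17.** The last bond cut is the benzylic O–C bond of a 4-methoxybenzyl ether on O7'. The 7'-phenol is the more acidic of the two lower-unit hydroxyls and has to be masked while O6' acts as the nucleophile. The PMB group is chosen because it leaves by oxidation, so no hydrogenation is needed next to the allylic C5–O and C8–O bonds.

**17 from 16.** The C8–H bond is cut, giving the C8 ketone 16. C8 is the last stereocentre and its hydroxyl must be trans to the C7 hydroxyl. Both the C6 and C7 hydroxyls lie on the face from which hydride has to arrive, so an intramolecular, hydroxyl-directed reduction fits this centre.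

**16 from 15.** The ketone is traced back to its dimethyl ketal. The carbonyl cannot be present while C6=C7 exists, because a 5-aryloxy-5,8-dihydro-8-one is the keto tautomer of a phenol. The ketal carries the C8 oxidation level through the route in a form that cannot enolise.

**15 from 14 (key disconnection).** The C6–O and C7–O bonds are cut together. In 14 the only stereocentre is C5 and the two ketal methoxy groups are twins, one on each face, so the aryloxy group alone decides the face of a cis-dihydroxylation. Cutting here gains two stereocentres from one, with no ring construction. The forward reaction must be anti-selective, must pick C6=C7 out of four C=C bonds, and must stay neutral.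

**14 from 7 and 13.** The C5–O bond is cut on the alkyl side, so that the phenol 13 displaces an activated C5 hydroxyl with inversion (Mitsunobu reaction). Arylating the C5 oxygen with a 6'-halochromone under copper catalysis would retain the C5 configuration, but it needs base and heat, or divalent copper under oxygen. A bis-allylic carbinol para to a ketal would be re-oxidised or would aromatise under those conditions. The inversion is allowed for by making the 5S alcohol 7.

**7 from 6.** The C5–H bond is cut. The dienone 6 has one ketone flanked by a fully substituted ring-fusion carbon and a CH=, which is the large/small pattern an oxazaborolidine-catalysed reduction needs. This is the only step in which absolute configuration is created.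

**6 from 5, 4, 1 and 2.** The ketal C8–O bond and the C5 carbonyl come from oxidative dearomatisation of the para-methoxyphenol 5. Compound 5 comes from 4 by cleavage of the one methyl ether that is chelated to the C4 carbonyl. The pyranone of 4 is cut at C2–C3 and O1–C2, that is a Claisen condensation of ketone 1 with ester 2 followed by cyclodehydration. The carbocycle is thus the benzene ring of 1 and is never built.

**13 from 11, 9, 8 and 2.** The C6'–O bond is cut to a C–Br bond (borylation, then oxidation). The bromide 11 is again cut to an acetophenone, 9, and ester 2. Compound 9 is the mono-PMB ether of 8, formed at the more acidic 4'-hydroxyl.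

## Alternatives that were turned down

**Alternative 1:** The C5–O and C8–O bonds are made together on a carbocycle taken from the chiral pool.
- Key step: photooxygenation of the shikimate-derived diene ester A2, a [4+2] addition across the diene termini on the face away from the acetonide, gives the bicyclic endoperoxide A1. Its O–O bridge holds the future C5 and C8 oxygens cis to each other and anti to the 6,7-acetonide.
- For: the absolute configuration is bought, and one cycloaddition fixes the whole relative pattern of C5–C8. On stereochemistry this is stronger than the chosen route, which needs three separate stereo-defining events.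
- Against: A1 contains none of the pyranone. The ester carbon must become C4, the alkene CH that is to be C8a must acquire the ring oxygen, and three more carbons with the phenylethyl chain must be attached. All of this has to be done on a substrate whose O–O bond is reducible and rearranges with base.
- Against: after O–O cleavage the C5 and C8 hydroxyls are both secondary and allylic and must be told apart. Because C5 then already has the right configuration, its aryl ether must be made with retention by arylating the oxygen, the bond construction the chosen route avoids.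
- Comparison: the sequence would be longer by many operations. The chosen strategy offers instead a substrate in which pyranone, side chain and the 5,8-oxygen pattern are present from the first step.

**Alternative 2:** The C6=C7 bond is cut, by ring-closing metathesis.
- Key step: the second-generation Grubbs catalyst joins the two vinyl groups of pyranone A4, which carries a 1-aryloxyallyl arm on the future C4a and a 1-silyloxyallyl arm on the future C8a. This closes the six-membered ring to the cis-5,8-dioxygenated dihydrochromone A3.
- For: six-ring closure of a 1,7-diene is very dependable. In A3 both allylic substituents lie on one face, so a later dihydroxylation is steered by two groups. C8 is already a carbinol, so there is no fragile C8 ketone and no late reduction. On these points it is stronger than the chosen route.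
- Against: the difficulty moves into A4. Two different carbinol centres, each flanked by a vinyl group and the electron-poor pyranone, must be set by two separate reagent-controlled steps on a 2,3-difunctionalised pyranone that itself has to be made.
- Against: the aryl ether must be installed on a carbinol whose SN2′ terminus is an unhindered vinyl CH2, whereas in 7 the corresponding position is neopentyl. A3 also has hydrogens at both C5 and C8 and therefore two routes of 1,4-elimination to an aromatic chromone, whereas 14 has one and it needs acid.
- Comparison: the step count is clearly higher. The chosen strategy has the carbocycle from the start and needs one asymmetric step.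

**Alternative 3:** The C4a–C5 and C8a–C8 bonds are cut, by a Diels–Alder reaction.
- Key step: the sulfinylpyranone A6 (of the enantiomeric series that gives A5 as drawn; dienophile across the future C4a=C8a bond) adds the 1-aryloxy-4-benzoyloxy diene A7. Thermal syn-elimination of the sulfinyl group then restores the γ-pyranone and gives the cis-5-aryloxy-8-benzoyloxy dihydrochromone A5.
- For: it is the most convergent plan. The whole lower unit arrives inside the diene, so the aryl ether is never made at a stereocentre. The E,E geometry of A7 becomes the cis-5,8 relationship, the sulfoxide can carry the absolute information, and C8 is set before dihydroxylation. Two C–C bonds and two stereocentres form in one step, which the chosen route cannot match.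
- Against: the two termini of A7 carry oxygen donors of similar strength, so the orientation of the addition rests on a small electronic difference. A γ-pyranone C=C is a reluctant dienophile.
- Against: the sulfoxide can eliminate toward C5 as well as toward C8a. A5 holds a good leaving group para to C5–H and can aromatise by 1,4-elimination. A7 needs its own synthesis with control of two enol geometries.
- Comparison: the chosen strategy forms no C–C bond on the carbocycle. Each of its selectivity questions is of a well-behaved kind: large versus small flank of a ketone, addition anti to an allylic oxygen, and hydroxyl-directed hydride delivery.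

Key step: step 9

Remark on the chemistry: the C5 ether bond is closed by SN2 inversion, so the reduction is run to the 5S alcohol. The change of the C5 descriptor from R in 14 to S in 15 is a change of CIP priorities only.

## Route

Step 1
Reactants: 1 2'-hydroxy-3',6'-dimethoxyacetophenone; 2 ethyl 3-phenylpropanoate
Product: 4 5,8-dimethoxy-2-(2-phenylethyl)-4H-chromen-4-one, via β-diketone 3 (not isolated)
Conditions: NaH, THF, reflux; then MeOH quench, HCl/MeOH, 50 °C
Reagents that add atoms: none
Why: Crossed Claisen condensation of the phenoxide–enolate dianion of 1 with ester 2 gives the 1,3-diketone; acid then closes the pyranone by hemiketalisation of the phenol onto the distal carbonyl and dehydration, the standard construction of 2-(2-phenylethyl)chromones.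

Step 2
Reactants: 4 5,8-dimethoxy-2-(2-phenylethyl)-4H-chromen-4-one
Product: 5 5-hydroxy-8-methoxy-2-(2-phenylethyl)-4H-chromen-4-one
Conditions: BCl3, CH2Cl2, −78 to 0 °C; aqueous work-up
Reagents that add atoms: none
Why: Chelation-controlled ether cleavage: BCl3 binds the C4 carbonyl and cleaves only the peri 5-methyl ether through a six-membered chelate, while the 8-methyl ether has no such assistance and stays.

Step 3
Reactants: 5 5-hydroxy-8-methoxy-2-(2-phenylethyl)-4H-chromen-4-one
Product: 6 8,8-dimethoxy-2-(2-phenylethyl)-4H-chromene-4,5(8H)-dione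
Conditions: PhI(OAc)2, MeOH, 0 °C; NaHCO3 work-up
Reagents that add atoms: methanol, CO
Why: Oxidative dearomatisation of a para-methoxyphenol with trivalent iodine: ligand exchange at the phenol oxygen and attack of methanol at the para carbon C8 with loss of iodobenzene give the quinone monoketal.

Step 4
Reactants: 6 8,8-dimethoxy-2-(2-phenylethyl)-4H-chromene-4,5(8H)-dione
Product: 7 (5S)-5-hydroxy-8,8-dimethoxy-2-(2-phenylethyl)-5,8-dihydro-4H-chromen-4-one
Conditions: (R)-Me-CBS oxazaborolidine (20 mol%), catecholborane, CH2Cl2, −78 °C; MeOH, then aq. NaHCO3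
Reagents that add atoms: none
Why: Corey–Bakshi–Shibata reduction of a cyclic dienone: the ketone binds the catalyst boron anti to its larger flank (the ring-fusion carbon C4a with its peri carbonyl) and takes hydride on one face, which by analogy with aryl alkyl ketones gives the 5S alcohol from the (R)-catalyst. Catecholborane reduces s-trans enones 1,2 and leaves C6=C7 and the pyranone carbonyl alone; the neutral work-up spares the acid-labile dienol ketal.

Step 5
Reactants: 8 5'-bromo-2',4'-dihydroxyacetophenone
Product: 9 5'-bromo-2'-hydroxy-4'-(4-methoxybenzyloxy)acetophenone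
Conditions: 4-methoxybenzyl chloride, K2CO3, acetone, reflux
Reagents that add atoms: 4-methoxybenzyl chloride, COc1ccc(CCl)cc1
Why: Williamson etherification; the 4'-hydroxyl, para to the acetyl group, is the more acidic one, while the 2'-hydroxyl is held in a hydrogen bond to the ketone, so mono-alkylation at O4' is expected.

Step 6
Reactants: 9 5'-bromo-2'-hydroxy-4'-(4-methoxybenzyloxy)acetophenone; 2 ethyl 3-phenylpropanoate
Product: 11 6-bromo-7-(4-methoxybenzyloxy)-2-(2-phenylethyl)-4H-chromen-4-one, via β-diketone 10 (not isolated)
Conditions: NaH, THF, reflux; then MeOH quench, HCl/MeOH (pH 1–2), 20 °C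
Reagents that add atoms: none
Why: The same Claisen condensation and cyclodehydration as in step 1; dilute methanolic acid at room temperature should dehydrate the 2-hydroxychromanone and is mild enough to keep the aryl PMB ether.

Step 7
Reactants: 11 6-bromo-7-(4-methoxybenzyloxy)-2-(2-phenylethyl)-4H-chromen-4-one
Product: 13 6-hydroxy-7-(4-methoxybenzyloxy)-2-(2-phenylethyl)-4H-chromen-4-one, via pinacol boronate 12 (not isolated)
Conditions: B2pin2, PdCl2(dppf) (5 mol%), KOAc, 1,4-dioxane, 90 °C; then NaBO3·4H2O, THF/H2O, 20 °C
Reagents that add atoms: bis(pinacolato)diboron, CC1(C)OB(OC1(C)C)B1OC(C)(C)C(C)(C)O1 (boryl group of 12); sodium perborate, [Na+].[Na+].O[B-]1(O)OO[B-](O)(O)OO1 (phenolic oxygen of 13)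
Why: Miyaura borylation (oxidative addition of the aryl bromide to zerovalent palladium, acetate-assisted transmetallation, reductive elimination) followed by oxidation of the C–B bond with 1,2-shift of the aryl group to oxygen; perborate is mild enough for the base-sensitive pyranone.

Step 8
Reactants: 7 (5S)-5-hydroxy-8,8-dimethoxy-2-(2-phenylethyl)-5,8-dihydro-4H-chromen-4-one; 13 6-hydroxy-7-(4-methoxybenzyloxy)-2-(2-phenylethyl)-4H-chromen-4-one
Product: 14 (5R)-8,8-dimethoxy-5-[Ar(PMB)-oxy]-2-(2-phenylethyl)-5,8-dihydro-4H-chromen-4-one
Conditions: PPh3, DIAD, THF, 0 to 20 °C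
Reagents that add atoms: none
Why: Mitsunobu etherification: the phenoxide of 13 displaces the C5 oxyphosphonium group by SN2 with inversion, turning the 5S alcohol into the 5R ether under essentially neutral conditions. The carbinol has no β-hydrogen that can be eliminated and the SN2′ terminus C7 is neopentyl next to the ketal carbon, so direct substitution at the doubly allylic C5 should dominate.

Step 9
Reactants: 14 (5R)-8,8-dimethoxy-5-[Ar(PMB)-oxy]-2-(2-phenylethyl)-5,8-dihydro-4H-chromen-4-one
Product: 15 (5S,6S,7R)-6,7-dihydroxy-8,8-dimethoxy-5-[Ar(PMB)-oxy]-2-(2-phenylethyl)-5,6,7,8-tetrahydro-4H-chromen-4-one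
Conditions: OsO4 (5 mol%), NMO, acetone/H2O (8:1), 20 °C; aq. Na2SO3 quench
Reagents that add atoms: osmium tetroxide (catalytic oxygen carrier), O=[Os](=O)(=O)=O; N-methylmorpholine N-oxide, C[N+]1([O-])CCOCC1; water, O
Why: Osmium tetroxide adds to C6=C7 in a concerted [3+2] cycloaddition to give an osmate ester of hexavalent osmium, which water hydrolyses to the cis-diol while NMO returns the metal to the octavalent state (Upjohn dihydroxylation); no ring is closed. The closest known reaction type is the osmylation of cyclic allylic ethers, which takes place anti to the allylic oxygen (Kishi's empirical rule). C5 is the only stereocentre of 14 and the two methoxy groups on C8 sit one on each face, so the facial bias comes from C5 alone. The bulky chromonyloxy group is pushed out of the ring plane by the peri C4 carbonyl and shields its own face, and the C5–O dipole also disfavours syn approach. Both new centres, C6 and C7, are therefore set together by the C5 configuration, giving the 5,6-trans, 6,7-cis triad (5S,6S,7R). Chemoselectivity is needed among four C=C bonds: the C2=C3 and C4a=C8a bonds of the two pyranones are vinylogous-ester alkenes of low nucleophilicity and C4a=C8a is tetrasubstituted, so the isolated cis-disubstituted C6=C7 bond should react first. The medium is neutral to slightly basic, which is required because acid would ionise the ketal and let 14 lose methanol to an aromatic chromone; once C6 and C7 are sp3 that escape is closed.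

Step 10
Reactants: 15 (5S,6S,7R)-6,7-dihydroxy-8,8-dimethoxy-5-[Ar(PMB)-oxy]-2-(2-phenylethyl)-5,6,7,8-tetrahydro-4H-chromen-4-one
Product: 16 (5S,6S,7R)-6,7-dihydroxy-5-[Ar(PMB)-oxy]-2-(2-phenylethyl)-6,7-dihydro-4H-chromene-4,8(5H)-dione
Conditions: 1 M aq. HCl/THF (1:4), 0 to 20 °C; pH 7 buffer; crude product used at once
Reagents that add atoms: water, O
Why: Acid-catalysed ketal hydrolysis through the C8 oxocarbenium ion; dilute aqueous acid in the cold should leave the aryl PMB ether and the C5 ether intact and should be too weak to enolise the α-ketol toward C7.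

Step 11
Reactants: 16 (5S,6S,7R)-6,7-dihydroxy-5-[Ar(PMB)-oxy]-2-(2-phenylethyl)-6,7-dihydro-4H-chromene-4,8(5H)-dione
Product: 17 (5S,6S,7R,8S)-6,7,8-trihydroxy-5-[Ar(PMB)-oxy]-2-(2-phenylethyl)-5,6,7,8-tetrahydro-4H-chromen-4-one
Conditions: Me4NBH(OAc)3, MeCN/AcOH (1:1), −30 to −10 °C
Reagents that add atoms: none
Why: Saksena–Evans hydroxyl-directed reduction: triacetoxyborohydride reduces the ketone only after exchanging an acetate for a substrate hydroxyl and then delivers hydride intramolecularly. The C7 hydroxyl (five-membered delivery) and the C6 hydroxyl (six-membered delivery) both lie on the face opposite the C5 aryloxy group, so hydride enters C8 from that face and the new hydroxyl appears trans to the C7 hydroxyl, which sets 8S.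

Step 12
Reactants: 17 (5S,6S,7R,8S)-6,7,8-trihydroxy-5-[Ar(PMB)-oxy]-2-(2-phenylethyl)-5,6,7,8-tetrahydro-4H-chromen-4-one
Product: 18 (5S,6S,7R,8S)-6,7,8-trihydroxy-5-{[7-hydroxy-4-oxo-2-(2-phenylethyl)-4H-chromen-6-yl]oxy}-2-(2-phenylethyl)-5,6,7,8-tetrahydro-4H-chromen-4-one
Conditions: DDQ, CH2Cl2/pH 7 phosphate buffer (10:1), 0 to 20 °C
Reagents that add atoms: none
Why: Oxidative PMB cleavage: hydride transfer from the electron-rich 4-methoxybenzyl group to DDQ gives an oxocarbenium ion that water hydrolyses to the free 7'-phenol; no stereocentre is touched, and the electron-poor allylic alcohols on the pyranone ring should be oxidised far more slowly than the PMB group.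

## Compound list

1 | 2'-hydroxy-3',6'-dimethoxyacetophenone | CC(=O)c1c(O)c(OC)ccc1OC | starting material
2 | ethyl 3-phenylpropanoate | CCOC(=O)CCc1ccccc1 | starting material
3 | 1-(2-hydroxy-3,6-dimethoxyphenyl)-5-phenylpentane-1,3-dione | O=C(CCc1ccccc1)CC(=O)c1c(O)c(OC)ccc1OC | intermediate
4 | 5,8-dimethoxy-2-(2-phenylethyl)-4H-chromen-4-one | COc1ccc(OC)c2oc(CCc3ccccc3)cc(=O)c12 | intermediate
5 | 5-hydroxy-8-methoxy-2-(2-phenylethyl)-4H-chromen-4-one | COc1ccc(O)c2c(=O)cc(CCc3ccccc3)oc12 | intermediate
6 | 8,8-dimethoxy-2-(2-phenylethyl)-4H-chromene-4,5(8H)-dione | O=C1C=CC(OC)(OC)c2oc(CCc3ccccc3)cc(=O)c12 | intermediate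
7 | (5S)-5-hydroxy-8,8-dimethoxy-2-(2-phenylethyl)-5,8-dihydro-4H-chromen-4-one | O=c1cc(CCc2ccccc2)oc2c1[C@@H](O)C=CC2(OC)OC | intermediate
8 | 5'-bromo-2',4'-dihydroxyacetophenone | CC(=O)c1cc(Br)c(O)cc1O | starting material
9 | 5'-bromo-2'-hydroxy-4'-(4-methoxybenzyloxy)acetophenone | CC(=O)c1cc(Br)c(OCc2ccc(OC)cc2)cc1O | intermediate
10 | 1-[5-bromo-2-hydroxy-4-(4-methoxybenzyloxy)phenyl]-5-phenylpentane-1,3-dione | O=C(CCc1ccccc1)CC(=O)c1cc(Br)c(OCc2ccc(OC)cc2)cc1O | intermediate
11 | 6-bromo-7-(4-methoxybenzyloxy)-2-(2-phenylethyl)-4H-chromen-4-one | O=c1cc(CCc2ccccc2)oc2cc(OCc3ccc(OC)cc3)c(Br)cc12 | intermediate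
12 | 7-(4-methoxybenzyloxy)-2-(2-phenylethyl)-6-(4,4,5,5-tetramethyl-1,3,2-dioxaborolan-2-yl)-4H-chromen-4-one | O=c1cc(CCc2ccccc2)oc2cc(OCc3ccc(OC)cc3)c(B3OC(C)(C)C(C)(C)O3)cc12 | intermediate
13 | 6-hydroxy-7-(4-methoxybenzyloxy)-2-(2-phenylethyl)-4H-chromen-4-one | O=c1cc(CCc2ccccc2)oc2cc(OCc3ccc(OC)cc3)c(O)cc12 | intermediate
14 | (5R)-8,8-dimethoxy-5-{[7-(4-methoxybenzyloxy)-4-oxo-2-(2-phenylethyl)-4H-chromen-6-yl]oxy}-2-(2-phenylethyl)-5,8-dihydro-4H-chromen-4-one | O=c1cc(CCc2ccccc2)oc2c1[C@H](Oc1cc3c(=O)cc(CCc4ccccc4)oc3cc1OCc1ccc(OC)cc1)C=CC2(OC)OC | intermediate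
15 | (5S,6S,7R)-6,7-dihydroxy-8,8-dimethoxy-5-{[7-(4-methoxybenzyloxy)-4-oxo-2-(2-phenylethyl)-4H-chromen-6-yl]oxy}-2-(2-phenylethyl)-5,6,7,8-tetrahydro-4H-chromen-4-one | O=c1cc(CCc2ccccc2)oc2c1[C@H](Oc1cc3c(=O)cc(CCc4ccccc4)oc3cc1OCc1ccc(OC)cc1)[C@@H](O)[C@@H](O)C2(OC)OC | intermediate
16 | (5S,6S,7R)-6,7-dihydroxy-5-{[7-(4-methoxybenzyloxy)-4-oxo-2-(2-phenylethyl)-4H-chromen-6-yl]oxy}-2-(2-phenylethyl)-6,7-dihydro-4H-chromene-4,8(5H)-dione | O=c1cc(CCc2ccccc2)oc2c1[C@H](Oc1cc3c(=O)cc(CCc4ccccc4)oc3cc1OCc1ccc(OC)cc1)[C@@H](O)[C@@H](O)C2=O | intermediate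
17 | (5S,6S,7R,8S)-6,7,8-trihydroxy-5-{[7-(4-methoxybenzyloxy)-4-oxo-2-(2-phenylethyl)-4H-chromen-6-yl]oxy}-2-(2-phenylethyl)-5,6,7,8-tetrahydro-4H-chromen-4-one | O=c1cc(CCc2ccccc2)oc2c1[C@H](Oc1cc3c(=O)cc(CCc4ccccc4)oc3cc1OCc1ccc(OC)cc1)[C@@H](O)[C@@H](O)[C@@H]2O | intermediate
18 | (5S,6S,7R,8S)-6,7,8-trihydroxy-5-{[7-hydroxy-4-oxo-2-(2-phenylethyl)-4H-chromen-6-yl]oxy}-2-(2-phenylethyl)-5,6,7,8-tetrahydro-4H-chromen-4-one | O=c1cc(CCc2ccccc2)oc2c1[C@H](Oc1cc3c(=O)cc(CCc4ccccc4)oc3cc1O)[C@@H](O)[C@@H](O)[C@@H]2O | target

## Step count and least certain steps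

Total: 12 steps. Longest linear sequence: 9 steps (steps 1, 2, 3, 4, 8, 9, 10, 11 and 12, from 1). The lower unit needs 3 steps (5 to 7) before the union.

**Step 9 (key step).**
- Risk: incomplete facial discrimination, that is partial osmylation on the face of the aryloxy group. The cyclohexa-1,4-diene ring is nearly flat and carries a methoxy group on each face at C8. Turnover may also be slow on an alkene flanked by two electron-withdrawing carbons, which lengthens the exposure of the ketal.
- Fallback (sets out from 7, returns at 16): the order of ether formation and dihydroxylation is reversed.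
  - Alcohol 7 is dihydroxylated under hydrogen-bond direction (stoichiometric OsO4·TMEDA, CH2Cl2, −78 °C, osmate ester released with ethylenediamine). This places the diol syn to the C5 hydroxyl and gives the all-cis triol (5R,6R,7R)-5,6,7-trihydroxy-8,8-dimethoxy-2-(2-phenylethyl)-5,6,7,8-tetrahydro-4H-chromen-4-one F1.
  - Acetonide formation under equilibrating conditions (2,2-dimethoxypropane, PPTS) should engage O6 and O7, because the C5 hydroxyl keeps its hydrogen bond to the C4 carbonyl. It gives the 6,7-acetonide (5R,6R,7R)-5-hydroxy-6,7-(isopropylidenedioxy)-8,8-dimethoxy-2-(2-phenylethyl)-5,6,7,8-tetrahydro-4H-chromen-4-one F2.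
  - Mitsunobu coupling of this acetonide with 13 inverts C5 and gives the aryl ether (5S,6R,7R)-5-[Ar(PMB)-oxy]-6,7-(isopropylidenedioxy)-8,8-dimethoxy-2-(2-phenylethyl)-5,6,7,8-tetrahydro-4H-chromen-4-one F3, with the aryloxy group anti to the dioxolane.
  - Aqueous HCl in THF removes acetonide and ketal together and gives 16.

**Step 8.**
- Risk: ionisation of the activated C5 oxygen instead of clean SN2 displacement, which would erode the C5 configuration. Attack of the phenoxide at C7 with allylic transposition, or collapse to an aromatic chromone by loss of methanol, are also possible.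
- Fallback (sets out from 6 and from 12, returns at 14): the ether is formed from the oxygen side, with retention.
  - Reduction of 6 with the (S)-Me-CBS catalyst gives the enantiomeric alcohol (5R)-5-hydroxy-8,8-dimethoxy-2-(2-phenylethyl)-5,8-dihydro-4H-chromen-4-one F4.
  - Boronate 12, isolated in this variant, is converted with KHF2 into potassium [7-(4-methoxybenzyloxy)-4-oxo-2-(2-phenylethyl)-4H-chromen-6-yl]trifluoroborate F5.
  - A Chan–Lam–Evans etherification (Cu(OAc)2·H2O, DMAP, 4 Å molecular sieves, O2, CH2Cl2, 20 °C) joins the two without breaking the C5–O bond and gives 14.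

**Step 4.**
- Risk: poor enantiofacial discrimination, because both flanks of the C5 carbonyl are sp2 ring carbons and the peri C4 carbonyl offers boron a second binding site. If only the sense is reversed, the other catalyst enantiomer is used.
- Fallback (sets out from 6, returns at 7): reduction with NaBH4 and CeCl3·7H2O in MeOH at −78 °C gives the racemic alcohol rac-5-hydroxy-8,8-dimethoxy-2-(2-phenylethyl)-5,8-dihydro-4H-chromen-4-one F6.
  - Kinetic resolution with Burkholderia cepacia lipase and vinyl acetate should acetylate the R enantiomer to (5R)-5-acetoxy-8,8-dimethoxy-2-(2-phenylethyl)-5,8-dihydro-4H-chromen-4-one F7 and leave 7, which is separated and carried on.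

**Step 10.**
- Risk: the ketal, deactivated by the neighbouring C7 hydroxyl and the electron-poor C8a, may hydrolyse only under acid strong enough to cleave the PMB ether as well. Acid-promoted enolisation of the α-ketol toward C7, followed by dehydration and aromatisation, is the other danger.
- Fallback (sets out from 15, returns at 18): both cleavages are accepted at once. TFA/H2O/CH2Cl2 with anisole as cation trap at 0 °C gives the phenol ketone (5S,6S,7R)-6,7-dihydroxy-5-{[7-hydroxy-4-oxo-2-(2-phenylethyl)-4H-chromen-6-yl]oxy}-2-(2-phenylethyl)-6,7-dihydro-4H-chromene-4,8(5H)-dione F8.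
  - The directed reduction with Me4NBH(OAc)3, which tolerates the free phenol, then gives 18 directly, so steps 11 and 12 are not needed.

**Step 11.**
- Risk: enolisation of the α-hydroxy ketone in the acetic acid medium before hydride delivery (epimerisation at C7 or dehydration), or loss of facial control if undirected hydride transfer competes.
- Fallback (sets out from 16, returns at 17): catalyst-controlled Noyori–Ikariya transfer hydrogenation with RuCl(p-cymene)[(S,S)-TsDPEN] in HCO2H/Et3N. C8a plays the part of the aryl group of an aryl ketone, for which this catalyst enantiomer gives the S carbinol. No new compound is made.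

**Step 6.**
- Risk: partial loss of the PMB group during the acid-catalysed cyclodehydration, or incomplete dehydration if the acid is kept weak.
- Fallback (sets out from 9, returns at 11): the Claisen product is cyclised under forcing conditions (conc. HCl/AcOH, 80 °C) with deliberate loss of the PMB group, giving 6-bromo-7-hydroxy-2-(2-phenylethyl)-4H-chromen-4-one F9. This is re-alkylated with 4-methoxybenzyl chloride and K2CO3 in DMF to give 11.

## Further compounds

F1 | step 9 | (5R,6R,7R)-5,6,7-trihydroxy-8,8-dimethoxy-2-(2-phenylethyl)-5,6,7,8-tetrahydro-4H-chromen-4-one | O=c1cc(CCc2ccccc2)oc2c1[C@@H](O)[C@@H](O)[C@@H](O)C2(OC)OC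
F2 | step 9 | (5R,6R,7R)-5-hydroxy-6,7-(isopropylidenedioxy)-8,8-dimethoxy-2-(2-phenylethyl)-5,6,7,8-tetrahydro-4H-chromen-4-one | O=c1cc(CCc2ccccc2)oc2c1[C@@H](O)[C@@H](OC3(C)C)[C@@H](O3)C2(OC)OC
F3 | step 9 | (5S,6R,7R)-6,7-(isopropylidenedioxy)-8,8-dimethoxy-5-{[7-(4-methoxybenzyloxy)-4-oxo-2-(2-phenylethyl)-4H-chromen-6-yl]oxy}-2-(2-phenylethyl)-5,6,7,8-tetrahydro-4H-chromen-4-one | O=c1cc(CCc2ccccc2)oc2c1[C@H](Oc1cc3c(=O)cc(CCc4ccccc4)oc3cc1OCc1ccc(OC)cc1)[C@@H](OC3(C)C)[C@@H](O3)C2(OC)OC
F4 | step 8 | (5R)-5-hydroxy-8,8-dimethoxy-2-(2-phenylethyl)-5,8-dihydro-4H-chromen-4-one | O=c1cc(CCc2ccccc2)oc2c1[C@H](O)C=CC2(OC)OC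
F5 | step 8 | potassium [7-(4-methoxybenzyloxy)-4-oxo-2-(2-phenylethyl)-4H-chromen-6-yl]trifluoroborate | [K+].F[B-](F)(F)c1cc2c(=O)cc(CCc3ccccc3)oc2cc1OCc1ccc(OC)cc1
F6 | step 4 | rac-5-hydroxy-8,8-dimethoxy-2-(2-phenylethyl)-5,8-dihydro-4H-chromen-4-one | O=c1cc(CCc2ccccc2)oc2c1C(O)C=CC2(OC)OC
F7 | step 4 | (5R)-5-acetoxy-8,8-dimethoxy-2-(2-phenylethyl)-5,8-dihydro-4H-chromen-4-one | O=c1cc(CCc2ccccc2)oc2c1[C@H](OC(C)=O)C=CC2(OC)OC
F8 | step 10 | (5S,6S,7R)-6,7-dihydroxy-5-{[7-hydroxy-4-oxo-2-(2-phenylethyl)-4H-chromen-6-yl]oxy}-2-(2-phenylethyl)-6,7-dihydro-4H-chromene-4,8(5H)-dione | O=c1cc(CCc2ccccc2)oc2c1[C@H](Oc1cc3c(=O)cc(CCc4ccccc4)oc3cc1O)[C@@H](O)[C@@H](O)C2=O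
F0 | step 11 | none | none
F9 | step 6 | 6-bromo-7-hydroxy-2-(2-phenylethyl)-4H-chromen-4-one | O=c1cc(CCc2ccccc2)oc2cc(O)c(Br)cc12
A1 | alternative 1 | methyl 7,8-(isopropylidenedioxy)-2,3-dioxabicyclo[2.2.2]oct-5-ene-5-carboxylate (endoperoxide anti to the acetonide) | COC(=O)C1=C[C@H]2OO[C@@H]1[C@H]1OC(C)(C)O[C@@H]21
A2 | alternative 1 | methyl (3R,4S)-3,4-(isopropylidenedioxy)cyclohexa-1,5-diene-1-carboxylate | COC(=O)C1=C[C@H]2OC(C)(C)O[C@H]2C=C1
A3 | alternative 2 | cis-8-(tert-butyldimethylsilyloxy)-5-{[7-(4-methoxybenzyloxy)-4-oxo-2-(2-phenylethyl)-4H-chromen-6-yl]oxy}-2-(2-phenylethyl)-5,8-dihydro-4H-chromen-4-one | O=c1cc(CCc2ccccc2)oc2c1[C@H](Oc1cc3c(=O)cc(CCc4ccccc4)oc3cc1OCc1ccc(OC)cc1)C=C[C@@H]2O[Si](C)(C)C(C)(C)C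
A4 | alternative 2 | 2-[1-(tert-butyldimethylsilyloxy)prop-2-en-1-yl]-3-(1-{[7-(4-methoxybenzyloxy)-4-oxo-2-(2-phenylethyl)-4H-chromen-6-yl]oxy}prop-2-en-1-yl)-6-(2-phenylethyl)-4H-pyran-4-one (carbinol centres as in A3) | O=c1cc(CCc2ccccc2)oc([C@@H](O[Si](C)(C)C(C)(C)C)C=C)c1[C@H](Oc1cc3c(=O)cc(CCc4ccccc4)oc3cc1OCc1ccc(OC)cc1)C=C
A5 | alternative 3 | cis-5-{[7-(4-methoxybenzyloxy)-4-oxo-2-(2-phenylethyl)-4H-chromen-6-yl]oxy}-4-oxo-2-(2-phenylethyl)-5,8-dihydro-4H-chromen-8-yl benzoate | O=c1cc(CCc2ccccc2)oc2c1[C@H](Oc1cc3c(=O)cc(CCc4ccccc4)oc3cc1OCc1ccc(OC)cc1)C=C[C@@H]2OC(=O)c1ccccc1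
A6 | alternative 3 | 2-(2-phenylethyl)-5-(4-tolylsulfinyl)-4H-pyran-4-one (sulfur configuration to be matched to the facial bias; left unspecified in the SMILES) | O=c1cc(CCc2ccccc2)occ1S(=O)c1ccc(C)cc1
A7 | alternative 3 | (1E,3E)-4-{[7-(4-methoxybenzyloxy)-4-oxo-2-(2-phenylethyl)-4H-chromen-6-yl]oxy}buta-1,3-dien-1-yl benzoate | O=C(O/C=C/C=C/Oc1cc2c(=O)cc(CCc3ccccc3)oc2cc1OCc1ccc(OC)cc1)c1ccccc1
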